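**First readings.** By 0.667 h the spring flask already reads 90.0% of its charged free monomer in chains. After that its free monomer stays level while its monomer in chains sinks.

the same everywhere: initiator 100 µM

| charge | free monomer | remark | time |
|---|---|---|---|
| spring | 20 mM | the very flask that is asked about, followed so far |  |
| winter | 10 mM | run made earlier |  |
| flask | 20 mM |  | 25 h |

- spring (time / h: monomer in chains / %, free monomer / %): 0.667: 90.0, 10.0; 1.33: 89.9, 9.6; 3.00: 88.4, 9.8; 8.00: 84.3, 9.8
- winter (time / h: monomer in chains / %, free monomer / %): 0.833: 80.2, 19.2; 2.00: 79.0, 19.4; 4.00: 77.9, 18.9; 10.0: 72.7, 20.0

(each reading ± 0.5 percentage points)

1. average number of monomer units in a chain (chains begun, living or dead) at 25 h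
2. part of the free monomer that has reacted at 25 h

- the average divides the monomer in chains by the number of chains begun, living and dead together
- the earlier runs do not show the number of chains; that part of a forecast is a guess

**Free monomer.** The spring readings of free monomer show no trend beyond their scatter, so I assume the level lasts and take the part reacted at 25 h as 90.2%.

**Two ways.** A first-order loss removes the same fraction in equal times at any charge, so each run gives its own half-life for monomer in chains. From first to last reading, the spring run gives 77.7 h and the winter run 64.7 h, so spring reads longer than winter. Neither need be cheating: the drops are just 5.7 percentage points and 7.5 points, with 0.5 points of scatter on each reading, so I read the gap as scatter. My holding time, the half-life of monomer in chains at the mean of both rates, is 70.6 h.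

**My reckoning.** Counted from the first spring reading, the holding time gives my estimate of 70.9% of the charged free monomer in chains at 25 h. The flask charges 200 monomer per initiator. Taking one chain per initiator, a guess since the runs do not show the number of chains, gives 142 units per chain.

**Forecast and result.** The forecast gives 144, above mine, and 90.2%, noting that the “mass balance does not close”. The flask gives 142 and 90.3%, with 0% of its initiator left.

    free monomer + living end → monomer in chains + living end, rate k1*[living end]*[free monomer] (k = 1900 /M/min)
    free monomer + initiator → living end + monomer in chains (k = 260 /M/min)
    monomer in chains → over-reaction product (k = 1.60 × 10⁻⁴ /min)
    monomer in chains + living end → free monomer + living end, rate k4*[living end] as long as [monomer in chains] is above zero (k = 3.70 /min)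

**Less initiator.** At 25 h this flask holds 71.1% in chains, where I reckoned 70.9%. A neighbouring flask differs only in its initiator, 0.025 mM, a quarter of the charge in this flask. I carry the holding time over unchanged, so my estimate for the neighbour is again 70.9% in chains, and one chain per initiator gives 567 units per chain. At 25 h the neighbour stands at 71.2% in chains and 9.74% free monomer, with 0% of its initiator left and 0.0250 mM of living end. At that time its average chain holds 570 units.

All runs stem from a simulated flask with made-up constants.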